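## Structural features

The target is an eremophilane, a cis-fused decalin in which ring A (C1–C5, C10) and ring B (C5–C10) share the C5–C10 bond; C5 is quaternary (β-methyl, C14) and C10 carries a β-hydrogen. Ring A bears the 3α-angelate and the 4β-methyl group (C15), so C3, C4, C5 and C10 form an unbroken row of stereocentres that continues with C9 (β-angelate) on ring B. C7 (β-isopropenyl) is set apart by C6 and the C8 ketone. The fragile groups are the two angelates (Z to E isomerisation, acyl shifts), the α-acyloxy ketone at C8/C9, and the β,γ-unsaturated ketone, whose C7 centre can epimerise and whose isopropenyl double bond can move into conjugation. In the chair–chair form with the C5 methyl equatorial on ring B (conformer Q below) the substituents at C3, C4, C7 and C9 are all equatorial, so the natural array is the thermodynamic one. The real difficulty is the quaternary C5 flanked by C4 and C10 in a cis-fused frame, under absolute control, together with two identical esters on hindered carbinols. The key step exploits the fact that the C9 carbinol, the C10–C5 ring fusion with its methyl-bearing C5, and the C3 oxygen lie in one row: an electrophilic C9 is attacked by C10 of a C5=C10 olefin, and the tertiary C5 cation is trapped by C4 of a C3 enol ether, closing ring B and ring A together. In the other chair–chair form (conformer P, C5 methyl axial on ring B) the carbonyl precursors of C3 and C9 are each shielded on one face by an axial substituent of C5, so one hydride reduction and one acylation operation can serve both positions.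

## Logic of the disconnections

**33 from 32.** No skeletal bond is cut; only the C7–H bond is re-formed. A chair closure of ring B necessarily leaves the isopropenyl group trans to the C5 methyl, so C7 is used as a control element and corrected last. The forward step must epimerise C7 under thermodynamic control without conjugating the isopropenyl group or disturbing C9.

**32 from 31 from 30.** The C8 carbonyl is traced to a silyl-protected carbinol (O–Si bond, then C8–H). During ring formation C8 must be an sp3, equatorial, coordinating substituent. The forward steps must remove silicon without acyl migration from O9 and oxidise without epimerisation.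

**30 from 27 and 28.** The two acyl–oxygen bonds at O3 and O9 are cut together, each releasing one molecule of 28. Both esters are the same, so one operation with two equivalents of the acid installs them. The demand is acylation of two hindered alcohols with retention of the Z geometry of the acyl group.

**27 from 26 from 25.** The C3–H and C9–H bonds are cut (hydride), and C9 is first taken to the ketone. This makes whichever C9 configuration the cyclisation delivers irrelevant and replaces an SN2 inversion that would have to pass syn to the axial C5 methyl. The demand is hydride delivery anti to the axial C5 substituents at both carbonyls, with C4 and C10 untouched.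

**25 from 24.** The C9–C10 and C4–C5 bonds are cut, removing both rings and four stereocentres in one step. The forward step needs a Z C5=C10 olefin for the cis fusion, trans (7S,8S) substituents to select one chair, and an E enol ether to place C15 β.

**24 from 23 from 22.** The aldehyde is traced to a benzyl-protected primary alcohol. The aldehyde and the enol ether cannot be carried together for long, and acid cannot be used once the enol ether is present, so the unmasking must be reductive and the oxidation buffered.

**22 from 21 from 20 from 19.** The E enol ether is traced through a 2-silyloxydiene to a vinyl ketone, and the C3–C4 bond is cut to an N-methoxy-N-methylamide and a vinyl nucleophile. This fixes the regiochemistry (only C2 can enolise) and the geometry (1,4-hydrogen addition to an s-cis diene). The demand is a hydrogenation that leaves three other alkenes alone.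

**19 from 17 and 7.** The C5–C6 bond is cut between an sp3 zinc reagent and a Z alkenyl iodide. This makes the route convergent and takes the olefin geometry from a geometrically defined iodide. The demand is zinc insertion and coupling without loss of the C7/C8 centres.

**17 from 16 from 15 from 14, and 14 from 11 and 12; 11 from 8 and 9.** The C7–C8 bond is cut as an auxiliary-controlled syn-aldol, which sets both stereocentres and the absolute configuration in one step. The acyl carbon becomes C6 and is reduced and turned into the iodide.

**7 from 4 and 5; 4 from 3 from 1.** The C1–C2 bond is cut as an amide-enolate alkylation of an allylic bromide. The Z iodoalkene comes from an alkyne by hydroxyl-directed trans-hydroalumination and iodination.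

## Other disconnections considered

**Alternative 1:** The cut is the C5–C6 bond of the cis-decalin A1, which still lacks the C7 side chain and the C3 oxygen. A1 is traced by a [3,3] shift to the bicyclo[2.2.2]octenol A2, which a Diels–Alder adduct of an oxidatively dearomatised guaiacol and a vinyl nucleophile would supply. In the forward step KH/18-crown-6 would form the alkoxide of A2; the vinyl terminus would bond to the methyl-bearing olefin carbon, the bond between the carbinol carbon and the bridgehead would break, and A1 would appear as its C7–C8 enolate.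
- In its favour: a concerted suprafacial shift in a rigid bicycle fixes the cis fusion and the quaternary C5. On reliability of the ring fusion it is at least the equal of the chosen plan. C8 and C9 arrive at the ketone and ketal levels, so no late correction at C9 is needed, which is better than the chosen plan. The bicyclic core is reached in fewer steps, which is also better.
- Against it here: A2 would be racemic unless a resolution or a chiral dienophile is added. The C3 oxygen and the C4 centre would have to come from the C3=C4 olefin by a face-selective hydroboration whose sense is not secured. The isopropenyl group would have to be built onto the C7 enolate indirectly.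
- Comparison: in structure it sets two of the six stereocentres against four in the chosen step. In mechanism it is pericyclic and stereospecific against a cationic relay. In step economy it is shorter before the key step and longer after it, and it has no source of absolute configuration.

**Alternative 2:** The cut is the C8–C9 bond of ring B in the ketol A3, traced to the dialdehyde A4 in which ring A is complete. In the forward step a triazolium-derived carbene would add to the C8 aldehyde and the resulting acyl anion equivalent would attack the C9 aldehyde (intramolecular crossed benzoin).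
- In its favour: A3 has exactly the 8-oxo-9-hydroxy array of the target, so ring B needs no oxidation-state changes afterwards; this is better than the chosen plan. The conditions are mild and metal-free, and on functional-group fidelity it is also better.
- Against it here: both aldehydes are α-branched, so which one becomes the nucleophile, and hence the regiochemistry of the ketol, is not secured. C7 and C10 are α to aldehydes and could epimerise under the basic conditions; epimerisation at C10 would erode the cis fusion. The hard part, ring A with four contiguous centres including C5, is left to earlier steps.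
- Comparison: in structure it forms one bond, one ring and one stereocentre against two bonds, two rings and four stereocentres. In mechanism it is a reversible umpolung under thermodynamic control against a kinetic chair relay. In step economy the total count is likely higher because ring A needs its own stereocontrolled synthesis.

**Alternative 3:** The cuts are C6–C7 and C5–C10. The cis-decalinone A5 is traced to the trienone A6, formed in the flask by oxidising the allylic alcohol A7. In the forward step the oxidation would unmask the methacryloyl dienophile, which would add to the 2,3-dioxygenated diene and close both rings.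
- In its favour: two rings, the quaternary C5 and the ring fusion come in one thermal step from an achiral chain. In bonds and rings formed per step it is the equal of the chosen plan. The C8 and C9 oxygens are differentiated from the start, and no aldehyde/enol ether pair has to coexist, which is better.
- Against it here: A5 lacks C15, the C3 oxygen and the C7 side chain. C4 is a ketone that must become a β-methyl-bearing carbon, C3 must be oxygenated and C7 alkylated. Cis versus trans fusion with an α-methyl dienophile is not secured, and the product is racemic without a chiral catalyst.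
- Comparison: in structure it sets two stereocentres against four. In mechanism it is a concerted cycloaddition with predictable regiochemistry but no relay of absolute configuration. In step economy it is shorter before and clearly longer after the key step.

Key step: step 15

**Remarks and assumptions**

- Eremophilane numbering is used (C1–C10 decalin, C11–C13 isopropenyl, C14 on C5, C15 on C4); β is the face of the C5 methyl. "7-epi" means isopropenyl α. TBS = tert-butyldimethylsilyl, TIPS = triisopropylsilyl, Bn = benzyl.
- Conformer P is the chair–chair form with the C5 methyl axial on ring B; conformer Q is the ring-flipped form. Compounds 25 and 26 are assumed to react from conformer P, the only form with the C7 and C8 substituents equatorial.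
- A Z enol ether (methyl cis to silyloxy, the usual result of 1,4-hydrosilylation of a vinyl ketone) would close ring A in a chair with C15 equatorial, that is trans to the C5 methyl (4α). Equilibration of the locked cyclisation product would also favour 4α. The precursor is therefore built with the E enol ether, which delivers the 4β-methyl directly.
- The C9 configuration from the cyclisation does not matter, because step 16 oxidises C9.
- Both carbinols of 27 are esterified in one operation, so step 18 consumes two equivalents of angelic acid.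

## Route

Step 1
Reactants: 1 but-2-yn-1-ol
Product: 3 (Z)-3-iodobut-2-en-1-ol, via cyclic alkenylalanate 2 (not isolated)
Conditions: NaAlH2(OCH2CH2OCH3)2, Et2O, 0 °C to rt; EtOAc; then I2, THF, −78 to 0 °C
Reagents that add atoms: iodine, II
Why: Hydroxyl-directed trans-hydroalumination of the propargylic alkoxide puts aluminium on C3 anti to the delivered hydride; iodinolysis with retention gives the Z iodide (iodine cis to the CH2OH group).

Step 2
Reactants: 3 (Z)-3-iodobut-2-en-1-ol
Product: 4 (Z)-1-bromo-3-iodobut-2-ene
Conditions: CBr4, PPh3, CH2Cl2, 0 °C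
Reagents that add atoms: tetrabromomethane, BrC(Br)(Br)Br
Why: Appel bromination of a primary allylic alcohol; substitution at the CH2 carbon leaves the alkenyl iodide and the olefin geometry untouched.

Step 3
Reactants: 5 N-methoxy-N-methylacetamide; 4 (Z)-1-bromo-3-iodobut-2-ene
Product: 7 (Z)-5-iodo-N-methoxy-N-methylhex-4-enamide, via lithium amide enolate 6 (not isolated)
Conditions: LiN(i-Pr)2, THF, −78 °C; then 4, −78 to −40 °C
Reagents that add atoms: none
Why: SN2 alkylation of an amide enolate by a primary allylic bromide forms C1–C2; the low temperature avoids elimination of the alkenyl iodide and decomposition of the enolate.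

Step 4
Reactants: 8 3-methylbut-3-enoic acid; 9 (S)-4-benzyloxazolidin-2-one
Product: 11 (S)-4-benzyl-3-(3-methylbut-3-enoyl)oxazolidin-2-one, via mixed pivalic anhydride 10 (not isolated)
Conditions: t-BuCOCl, Et3N, THF, −20 °C; then 9, LiCl, −20 °C to rt
Reagents that add atoms: none
Why: N-acylation of the oxazolidinone through the mixed anhydride with LiCl activation; the weak base and low temperature keep the β,γ-double bond out of conjugation.

Step 5
Reactants: 11 (S)-4-benzyl-3-(3-methylbut-3-enoyl)oxazolidin-2-one; 12 2-(benzyloxy)acetaldehyde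
Product: 14 (S)-4-benzyl-3-[(2S,3S)-4-(benzyloxy)-3-hydroxy-2-(prop-1-en-2-yl)butanoyl]oxazolidin-2-one, via dibutylboron Z-enolate 13 (not isolated)
Conditions: Bu2BOTf, Et3N, CH2Cl2, 0 °C; 12, −78 to 0 °C; pH 7 buffer, MeOH, H2O2
Reagents that add atoms: none
Why: Evans syn-aldol: the Z boron enolate reacts at its α-carbon through a Zimmerman–Traxler chair on the face away from the benzyl group, setting C7 and C8 (2S,3S) in one step; the isopropenyl group stays unconjugated.

Step 6
Reactants: 14 (S)-4-benzyl-3-[(2S,3S)-4-(benzyloxy)-3-hydroxy-2-(prop-1-en-2-yl)butanoyl]oxazolidin-2-one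
Product: 15 (S)-4-benzyl-3-[(2S,3S)-4-(benzyloxy)-3-(TBS-oxy)-2-(prop-1-en-2-yl)butanoyl]oxazolidin-2-one
Conditions: TBSOTf, 2,6-lutidine, CH2Cl2, −78 to 0 °C
Reagents that add atoms: tert-butyldimethylsilyl trifluoromethanesulfonate, CC(C)(C)[Si](C)(C)OS(=O)(=O)C(F)(F)F
Why: Silylation of the secondary aldol hydroxyl with a silyl triflate and a hindered base; no retro-aldol or epimerisation is expected under these non-nucleophilic conditions.

Step 7
Reactants: 15 (S)-4-benzyl-3-[(2S,3S)-4-(benzyloxy)-3-(TBS-oxy)-2-(prop-1-en-2-yl)butanoyl]oxazolidin-2-one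
Product: 16 (2R,3S)-4-(benzyloxy)-3-(TBS-oxy)-2-(prop-1-en-2-yl)butan-1-ol
Conditions: LiBH4, MeOH (1 equiv), THF, 0 °C
Reagents that add atoms: none
Why: Reductive removal of the auxiliary: borohydride attacks the exocyclic imide carbonyl and the acyl carbon becomes the C6 carbinol; the descriptor at C7 changes only through priorities.

Step 8
Reactants: 16 (2R,3S)-4-(benzyloxy)-3-(TBS-oxy)-2-(prop-1-en-2-yl)butan-1-ol
Product: 17 {[(2S,3S)-1-(benzyloxy)-4-iodo-3-(prop-1-en-2-yl)butan-2-yl]oxy}(tert-butyl)dimethylsilane
Conditions: I2, PPh3, imidazole, CH2Cl2, 0 °C to rt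
Reagents that add atoms: iodine, II
Why: Appel-type iodination of the primary alcohol through the alkoxyphosphonium salt; the stereocentres are not involved.

Step 9
Reactants: 17 {[(2S,3S)-1-(benzyloxy)-4-iodo-3-(prop-1-en-2-yl)butan-2-yl]oxy}(tert-butyl)dimethylsilane; 7 (Z)-5-iodo-N-methoxy-N-methylhex-4-enamide
Product: 19 (4Z,7S,8S)-9-(benzyloxy)-8-(TBS-oxy)-N-methoxy-N,5-dimethyl-7-(prop-1-en-2-yl)non-4-enamide, via alkylzinc iodide 18 (not isolated)
Conditions: Zn dust, LiCl, THF, 40 °C; then 7, PdCl2(dppf) (5 mol %; dppf = 1,1'-bis(diphenylphosphino)ferrocene), THF, rt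
Reagents that add atoms: none
Why: Negishi sp3–sp2 coupling: zinc insertion into the primary iodide, then zerovalent palladium couples the alkylzinc with the alkenyl iodide with retention of the Z geometry (C5–C6 bond); the amide, silyl ether and benzyl ether are inert to the zinc reagent.

Step 10
Reactants: 19 (4Z,7S,8S)-9-(benzyloxy)-8-(TBS-oxy)-N-methoxy-N,5-dimethyl-7-(prop-1-en-2-yl)non-4-enamide
Product: 20 (6Z,9S,10S)-11-(benzyloxy)-10-(TBS-oxy)-7-methyl-9-(prop-1-en-2-yl)undeca-1,6-dien-3-one
Conditions: CH2=CHMgBr, THF, −78 to 0 °C; inverse quench into cold aq. KHSO4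
Reagents that add atoms: vinylmagnesium bromide, C=C[Mg]Br
Why: Weinreb ketone synthesis: the chelated tetrahedral adduct prevents over-addition, and the acidic inverse quench keeps the released amine from adding to the vinyl ketone.

Step 11
Reactants: 20 (6Z,9S,10S)-11-(benzyloxy)-10-(TBS-oxy)-7-methyl-9-(prop-1-en-2-yl)undeca-1,6-dien-3-one
Product: 21 (3Z,6Z,9S,10S)-11-(benzyloxy)-10-(TBS-oxy)-7-methyl-9-(prop-1-en-2-yl)-3-(TIPS-oxy)undeca-1,3,6-triene
Conditions: i-Pr3SiOTf, Et3N, CH2Cl2, −78 to 0 °C
Reagents that add atoms: triisopropylsilyl trifluoromethanesulfonate, CC(C)[Si](C(C)C)(C(C)C)OS(=O)(=O)C(F)(F)F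
Why: Soft enolisation and O-silylation; the vinyl side has no α-hydrogen, so only C2 can enolise, which gives the 2-silyloxydiene with the chain trans to the vinyl group.

Step 12
Reactants: 21 (3Z,6Z,9S,10S)-11-(benzyloxy)-10-(TBS-oxy)-7-methyl-9-(prop-1-en-2-yl)-3-(TIPS-oxy)undeca-1,3,6-triene
Product: 22 (2E,6Z,9S,10S)-11-(benzyloxy)-10-(TBS-oxy)-7-methyl-9-(prop-1-en-2-yl)-3-(TIPS-oxy)undeca-2,6-diene
Conditions: (η6-naphthalene)Cr(CO)3 (10 mol %), H2 (4 atm), THF, 40 °C
Reagents that add atoms: none
Why: 1,4-Hydrogenation of a conjugated diene by an arene–Cr(CO)3 catalyst: the zerovalent chromium fragment binds the s-cis diene and delivers hydrogen to both termini (C2 and C15), so the new C3=C4 bond has C2 and C15 cis, which is the E enol ether; isolated alkenes are not reduced.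

Step 13
Reactants: 22 (2E,6Z,9S,10S)-11-(benzyloxy)-10-(TBS-oxy)-7-methyl-9-(prop-1-en-2-yl)-3-(TIPS-oxy)undeca-2,6-diene
Product: 23 (2S,3S,5Z,9E)-2-(TBS-oxy)-5-methyl-3-(prop-1-en-2-yl)-9-(TIPS-oxy)undeca-5,9-dien-1-ol
Conditions: lithium 4,4'-di-tert-butylbiphenylide, THF, −78 °C; aq. NH4Cl at −78 °C
Reagents that add atoms: none
Why: Electron-transfer cleavage of the benzyl C–O bond by an arene radical anion; silyl ethers, the enol ether and unconjugated alkenes are not reducible at −78 °C, and the cold quench limits silyl migration to the new alkoxide.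

Step 14
Reactants: 23 (2S,3S,5Z,9E)-2-(TBS-oxy)-5-methyl-3-(prop-1-en-2-yl)-9-(TIPS-oxy)undeca-5,9-dien-1-ol
Product: 24 (2S,3S,5Z,9E)-2-(TBS-oxy)-5-methyl-3-(prop-1-en-2-yl)-9-(TIPS-oxy)undeca-5,9-dienal
Conditions: Dess–Martin periodinane, NaHCO3, CH2Cl2, 0 °C; used at once
Reagents that add atoms: none
Why: Buffered Dess–Martin oxidation of the primary alcohol; the neutral medium preserves the enol ether and the α-silyloxy stereocentre.

Step 15
Reactants: 24 (2S,3S,5Z,9E)-2-(TBS-oxy)-5-methyl-3-(prop-1-en-2-yl)-9-(TIPS-oxy)undeca-5,9-dienal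
Product: 25 8β-(TBS-oxy)-9α-hydroxy-7-epi-10βH-eremophil-11-en-3-one (4β,5β-dimethyl, 7α-isopropenyl)
Conditions: MeAlCl2 (2.5 equiv), CH2Cl2, −78 °C, slow addition of 24 to a final 0.003 M; Et3N, then aq. KNaC4H4O6
Reagents that add atoms: none
Why: MeAlCl2 binds the C9 aldehyde and the neighbouring C8 silyloxy oxygen; C10 of the Z C5=C10 olefin attacks the activated carbonyl (6-endo closure of ring B, tertiary C5 cation), the enol ether captures the cation through C4 (second 6-endo closure, ring A), and chloride then removes the silyl group from the C3 silyloxycarbenium ion. The closest known reaction type is the Lewis-acid, carbonyl- or acetal-initiated cation–olefin bicyclisation terminated by a silyl enol ether, with the Stork–Eschenmoser stereochemical course. C5 and C10: antiperiplanar addition across the Z olefin in a chair makes the C5 methyl and H-10 cis. Their absolute sense follows from C7 and C8: only one chair keeps both the isopropenyl and the silyloxy group equatorial (the other puts the isopropenyl syn-axial to the C5 methyl), so the (7S,8S) pair relays to 5β-methyl and 10β-H. C4: the E enol ether carries C15 cis to C2, which becomes the axial β position in the chair closure of ring A. C9: chelation holds the carbonyl oxygen syn to the C8 oxygen and hence equatorial (9α); this centre is erased in step 16. The step needs bicyclisation to outrun intermolecular Mukaiyama aldol addition, proton loss from the C5 cation and attack on the isopropenyl group: high dilution and slow addition suppress the bimolecular path, six-membered capture by the enol ether should be faster than elimination, and the isopropenyl group could only react through a disfavoured 5-endo closure.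

Step 16
Reactants: 25 8β-(TBS-oxy)-9α-hydroxy-7-epi-10βH-eremophil-11-en-3-one
Product: 26 8β-(TBS-oxy)-7-epi-10βH-eremophil-11-ene-3,9-dione
Conditions: Dess–Martin periodinane, NaHCO3, CH2Cl2, 0 °C to rt
Reagents that add atoms: none
Why: Dess–Martin oxidation of the C9 carbinol; the buffered, base-free medium should leave the epimerisable C4 and C10 centres untouched, and either C9 epimer of 25 converges here.

Step 17
Reactants: 26 8β-(TBS-oxy)-7-epi-10βH-eremophil-11-ene-3,9-dione
Product: 27 8β-(TBS-oxy)-7-epi-10βH-eremophil-11-ene-3α,9β-diol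
Conditions: LiBH(s-Bu)3 (3 equiv), THF, −78 °C; AcOH at −78 °C; pH 7 buffer, H2O2, 0 °C
Reagents that add atoms: none
Why: Steric approach control with a bulky borohydride in conformer P: at C9 the β face is blocked by the axial C5 methyl, so hydride enters from α (9β-OH); at C3 the α face is blocked by the axial C6 methylene, so hydride enters from β (3α-OH); the pattern is that of ketones flanked by a syn-axial substituent in cis-fused steroids.

Step 18
Reactants: 27 8β-(TBS-oxy)-7-epi-10βH-eremophil-11-ene-3α,9β-diol; 28 angelic acid (two equivalents are consumed)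
Product: 30 3α,9β-bis(angeloyloxy)-8β-(TBS-oxy)-7-epi-10βH-eremophil-11-ene, via mixed angelic trichlorobenzoic anhydride 29 (not isolated)
Conditions: 28 (2.6 equiv), 2,4,6-Cl3C6H2COCl (2.6 equiv), Et3N (5 equiv), toluene, rt; then 27, toluene, 80 °C
Reagents that add atoms: angelic acid (second equivalent), C/C=C(/C)C(=O)O
Why: Yamaguchi esterification: two molecules of the mixed anhydride each transfer one angeloyl group, one to O3 and one to O9, with retention at carbon; leaving out a nucleophilic pyridine catalyst avoids the addition–elimination path that turns angelates into tiglates.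

Step 19
Reactants: 30 3α,9β-bis(angeloyloxy)-8β-(TBS-oxy)-7-epi-10βH-eremophil-11-ene
Product: 31 3α,9β-bis(angeloyloxy)-7-epi-10βH-eremophil-11-en-8β-ol
Conditions: HF·pyridine, pyridine, THF, 0 °C to rt
Reagents that add atoms: none
Why: Fluoride-driven cleavage of the Si–O bond in a buffered, weakly acidic medium, which disfavours migration of the neighbouring angeloyl group and leaves the esters and the alkene intact.

Step 20
Reactants: 31 3α,9β-bis(angeloyloxy)-7-epi-10βH-eremophil-11-en-8β-ol
Product: 32 3α,9β-bis(angeloyloxy)-7-epi-10βH-eremophil-11-en-8-one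
Conditions: Dess–Martin periodinane, NaHCO3, CH2Cl2, 0 °C to rt
Reagents that add atoms: none
Why: Dess–Martin oxidation of the C8 carbinol to the α-acyloxy ketone under neutral conditions.

Step 21
Reactants: 32 3α,9β-bis(angeloyloxy)-7-epi-10βH-eremophil-11-en-8-one
Product: 33 3α,9β-bis(angeloyloxy)-10βH-eremophil-11-en-8-one, (3R,4R,5R,7R,9R,10S), the target
Conditions: DBU (0.2 equiv), toluene, 0 °C to rt, stopped once C7 has equilibrated; AcOH
Reagents that add atoms: none
Why: Base-mediated epimerisation at C7 through the dienolate with kinetic reprotonation at the α-carbon; in 32 either the C9 ester is syn-axial to the C5 methyl (conformer P) or the isopropenyl group is axial (conformer Q), whereas 33 has the substituents at C3, C4, C7 and C9 all equatorial in conformer Q, which is the driving force.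

## Compound list

1 | but-2-yn-1-ol | CC#CCO | starting material
2 | sodium 2,2-bis(2-methoxyethoxy)-3-methyl-2,5-dihydro-1,2-oxaluminol-2-uide (cyclic alkenylalanate, not isolated) | CC1=CCO[Al-]1(OCCOC)OCCOC.[Na+] | intermediate
3 | (Z)-3-iodobut-2-en-1-ol | C/C(I)=C/CO | intermediate
4 | (Z)-1-bromo-3-iodobut-2-ene | C/C(I)=C/CBr | intermediate
5 | N-methoxy-N-methylacetamide | CC(=O)N(C)OC | starting material
6 | lithium 1-[methoxy(methyl)amino]ethen-1-olate (not isolated) | [Li+].C=C([O-])N(C)OC | intermediate
7 | (Z)-5-iodo-N-methoxy-N-methylhex-4-enamide | CON(C)C(=O)CC/C=C(/C)I | intermediate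
8 | 3-methylbut-3-enoic acid | C=C(C)CC(=O)O | starting material
9 | (S)-4-benzyloxazolidin-2-one | O=C1N[C@@H](Cc2ccccc2)CO1 | starting material
10 | 3-methylbut-3-enoic pivalic anhydride (not isolated) | C=C(C)CC(=O)OC(=O)C(C)(C)C | intermediate
11 | (S)-4-benzyl-3-(3-methylbut-3-enoyl)oxazolidin-2-one | C=C(C)CC(=O)N1[C@@H](Cc2ccccc2)COC1=O | intermediate
12 | 2-(benzyloxy)acetaldehyde | O=CCOCc1ccccc1 | starting material
13 | (S)-4-benzyl-3-[(1Z)-1-(dibutylboranyloxy)-3-methylbuta-1,3-dien-1-yl]oxazolidin-2-one (not isolated) | C=C(C)/C=C(\OB(CCCC)CCCC)N1[C@@H](Cc2ccccc2)COC1=O | intermediate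
14 | (S)-4-benzyl-3-[(2S,3S)-4-(benzyloxy)-3-hydroxy-2-(prop-1-en-2-yl)butanoyl]oxazolidin-2-one | C=C(C)[C@H](C(=O)N1[C@@H](Cc2ccccc2)COC1=O)[C@H](O)COCc1ccccc1 | intermediate
15 | (S)-4-benzyl-3-[(2S,3S)-4-(benzyloxy)-3-(TBS-oxy)-2-(prop-1-en-2-yl)butanoyl]oxazolidin-2-one | C=C(C)[C@H](C(=O)N1[C@@H](Cc2ccccc2)COC1=O)[C@H](O[Si](C)(C)C(C)(C)C)COCc1ccccc1 | intermediate
16 | (2R,3S)-4-(benzyloxy)-3-(TBS-oxy)-2-(prop-1-en-2-yl)butan-1-ol | C=C(C)[C@H](CO)[C@H](O[Si](C)(C)C(C)(C)C)COCc1ccccc1 | intermediate
17 | {[(2S,3S)-1-(benzyloxy)-4-iodo-3-(prop-1-en-2-yl)butan-2-yl]oxy}(tert-butyl)dimethylsilane | C=C(C)[C@H](CI)[C@H](O[Si](C)(C)C(C)(C)C)COCc1ccccc1 | intermediate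
18 | [(2S,3S)-4-(benzyloxy)-3-(TBS-oxy)-2-(prop-1-en-2-yl)butyl]zinc iodide (not isolated) | C=C(C)[C@H](C[Zn]I)[C@H](O[Si](C)(C)C(C)(C)C)COCc1ccccc1 | intermediate
19 | (4Z,7S,8S)-9-(benzyloxy)-8-(TBS-oxy)-N-methoxy-N,5-dimethyl-7-(prop-1-en-2-yl)non-4-enamide | C=C(C)[C@H](C/C(C)=C\CCC(=O)N(C)OC)[C@H](O[Si](C)(C)C(C)(C)C)COCc1ccccc1 | intermediate
20 | (6Z,9S,10S)-11-(benzyloxy)-10-(TBS-oxy)-7-methyl-9-(prop-1-en-2-yl)undeca-1,6-dien-3-one | C=C(C)[C@H](C/C(C)=C\CCC(=O)C=C)[C@H](O[Si](C)(C)C(C)(C)C)COCc1ccccc1 | intermediate
21 | (3Z,6Z,9S,10S)-11-(benzyloxy)-10-(TBS-oxy)-7-methyl-9-(prop-1-en-2-yl)-3-(TIPS-oxy)undeca-1,3,6-triene | C=C(C)[C@H](C/C(C)=C\C/C=C(\O[Si](C(C)C)(C(C)C)C(C)C)C=C)[C@H](O[Si](C)(C)C(C)(C)C)COCc1ccccc1 | intermediate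
22 | (2E,6Z,9S,10S)-11-(benzyloxy)-10-(TBS-oxy)-7-methyl-9-(prop-1-en-2-yl)-3-(TIPS-oxy)undeca-2,6-diene | C=C(C)[C@H](C/C(C)=C\CC/C(O[Si](C(C)C)(C(C)C)C(C)C)=C\C)[C@H](O[Si](C)(C)C(C)(C)C)COCc1ccccc1 | intermediate
23 | (2S,3S,5Z,9E)-2-(TBS-oxy)-5-methyl-3-(prop-1-en-2-yl)-9-(TIPS-oxy)undeca-5,9-dien-1-ol | C=C(C)[C@H](C/C(C)=C\CC/C(O[Si](C(C)C)(C(C)C)C(C)C)=C\C)[C@H](O[Si](C)(C)C(C)(C)C)CO | intermediate
24 | (2S,3S,5Z,9E)-2-(TBS-oxy)-5-methyl-3-(prop-1-en-2-yl)-9-(TIPS-oxy)undeca-5,9-dienal | C=C(C)[C@H](C/C(C)=C\CC/C(O[Si](C(C)C)(C(C)C)C(C)C)=C\C)[C@H](O[Si](C)(C)C(C)(C)C)C=O | intermediate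
25 | 8β-(TBS-oxy)-9α-hydroxy-7-epi-10βH-eremophil-11-en-3-one | C=C(C)[C@@H]1C[C@@]2(C)[C@H](CCC(=O)[C@@H]2C)[C@H](O)[C@H]1O[Si](C)(C)C(C)(C)C | intermediate
26 | 8β-(TBS-oxy)-7-epi-10βH-eremophil-11-ene-3,9-dione | C=C(C)[C@@H]1C[C@@]2(C)[C@H](CCC(=O)[C@@H]2C)C(=O)[C@H]1O[Si](C)(C)C(C)(C)C | intermediate
27 | 8β-(TBS-oxy)-7-epi-10βH-eremophil-11-ene-3α,9β-diol | C=C(C)[C@@H]1C[C@@]2(C)[C@H](CC[C@@H](O)[C@@H]2C)[C@@H](O)[C@H]1O[Si](C)(C)C(C)(C)C | intermediate
28 | angelic acid, (Z)-2-methylbut-2-enoic acid | C/C=C(/C)C(=O)O | starting material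
29 | (Z)-2-methylbut-2-enoic 2,4,6-trichlorobenzoic anhydride (not isolated) | C/C=C(/C)C(=O)OC(=O)c1c(Cl)cc(Cl)cc1Cl | intermediate
30 | 3α,9β-bis(angeloyloxy)-8β-(TBS-oxy)-7-epi-10βH-eremophil-11-ene | C=C(C)[C@@H]1C[C@@]2(C)[C@H](CC[C@@H](OC(=O)/C(C)=C\C)[C@@H]2C)[C@@H](OC(=O)/C(C)=C\C)[C@H]1O[Si](C)(C)C(C)(C)C | intermediate
31 | 3α,9β-bis(angeloyloxy)-7-epi-10βH-eremophil-11-en-8β-ol | C=C(C)[C@@H]1C[C@@]2(C)[C@H](CC[C@@H](OC(=O)/C(C)=C\C)[C@@H]2C)[C@@H](OC(=O)/C(C)=C\C)[C@H]1O | intermediate
32 | 3α,9β-bis(angeloyloxy)-7-epi-10βH-eremophil-11-en-8-one | C=C(C)[C@@H]1C[C@@]2(C)[C@H](CC[C@@H](OC(=O)/C(C)=C\C)[C@@H]2C)[C@@H](OC(=O)/C(C)=C\C)C1=O | intermediate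
33 | 3α,9β-bis(angeloyloxy)-10βH-eremophil-11-en-8-one, (3R,4R,5R,7R,9R,10S) | C=C(C)[C@H]1C[C@@]2(C)[C@H](CC[C@@H](OC(=O)/C(C)=C\C)[C@@H]2C)[C@@H](OC(=O)/C(C)=C\C)C1=O | target

## Step count and least certain steps

Total: 21 steps. Longest linear sequence: 18 steps (steps 4–8, then 9–21); the other branch (steps 1–3) joins at step 9.

**Step 15 (key step).** The most likely failure is diversion before the second ring closes: the activated aldehyde may be intercepted by the enol ether of another molecule, or the C5 cation may lose a proton, because the enol ether is the most nucleophilic group present while the aldehyde is activated. Leakage at C4 through a boat closure of ring A is the second concern.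
Fallback, from 23 back to 25: the two closures are separated so that no enol ether is present during aldehyde activation.
- Mild acid hydrolysis of the enol ether of 23 would give the keto alcohol (2S,3S,5Z)-2-(TBS-oxy)-1-hydroxy-5-methyl-3-(prop-1-en-2-yl)undec-5-en-9-one F1.
- Oxidation would give the keto aldehyde (2S,3S,5Z)-2-(TBS-oxy)-5-methyl-9-oxo-3-(prop-1-en-2-yl)undec-5-enal F2.
- TiCl4 at −78 °C would close ring B in a Prins reaction in which chloride captures the C5 cation, giving the chloro alcohol 5-chloro-8β-(TBS-oxy)-9α-hydroxy-4,5-seco-7-epi-10βH-eremophil-11-en-3-one F3 with the same chair relay to C10.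
- Kinetic enolisation with lithium 2,2,6,6-tetramethylpiperidide/LiBr and in-situ Me3SiCl would silylate O9 and give the E trimethylsilyl enol ether 5-chloro-8β-(TBS-oxy)-3,9α-bis(trimethylsilyloxy)-4,5-seco-7-epi-10βH-eremophila-3E,11-diene F4, together with its C2 regioisomer 5-chloro-8β-(TBS-oxy)-3,9α-bis(trimethylsilyloxy)-4,5-seco-7-epi-10βH-eremophila-2E,11-diene F5, which cannot close a six-membered ring.
- TiCl4 or ZnBr2 would then ionise the tertiary chloride, the enol ether would close ring A (tert-alkylation of a silyl enol ether), and aqueous work-up would release 25.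

**Step 12.** The most likely failure is slow or unselective hydrogen transfer: sluggish turnover with the hindered silyloxydiene, double-bond migration by chromium hydride species, or erosion of the E geometry.
Fallback, from 19 back to 22: EtMgBr would convert 19 into the ethyl ketone (6Z,9S,10S)-11-(benzyloxy)-10-(TBS-oxy)-7-methyl-9-(prop-1-en-2-yl)undec-6-en-3-one F6. Kinetic E-selective enolisation (lithium 2,2,6,6-tetramethylpiperidide, LiBr, THF, −78 °C) and O-silylation with i-Pr3SiOTf would give 22 together with the C2 regioisomer (3E,6Z,9S,10S)-11-(benzyloxy)-10-(TBS-oxy)-7-methyl-9-(prop-1-en-2-yl)-3-(TIPS-oxy)undeca-3,6-diene F7. The isomers would be separated, or carried on together, since only 22 can cyclise.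

**Step 17.** The most likely failure is migration of the C8 silyl group onto the new cis C9 alkoxide if the hindered C9 carbonyl has to be reduced above −78 °C; incomplete face selectivity at C3 is the second concern, because both faces carry an axial neighbour.
Fallback, from 26 back to 30, with no new compound (F0): the reduction and the acylation would be merged. The lithium alkoxides formed at −78 °C would be trapped in the same flask with commercial (Z)-2-methylbut-2-enoic anhydride (alkoxide acylation, which also keeps the Z geometry), so that no free C9 alkoxide survives to work-up.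

**Step 18.** The most likely failure is incomplete acylation of the 9β-hydroxyl (syn-axial to the C5 methyl and next to the silyl ether), which would leave the 3α-monoester, with Z to E isomerisation of the angeloyl group if the reaction is forced.
Fallback, from 27 back to 30: the diol would be acylated with the less hindered 2-[bis(2,2,2-trifluoroethoxy)phosphoryl]propanoic acid (carbodiimide coupling) to give 3α,9β-bis{2-[bis(2,2,2-trifluoroethoxy)phosphoryl]propanoyloxy}-8β-(TBS-oxy)-7-epi-10βH-eremophil-11-ene F8. A Still–Gennari olefination with acetaldehyde (KN(SiMe3)2, 18-crown-6, THF, −78 °C) would then build both Z-configured angelates on the molecule.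

**Step 21.** The most likely failure is over-isomerisation: under base the dienolate can reprotonate at the terminal carbon and move the isopropenyl double bond into conjugation, and prolonged exposure can also epimerise C9 or shift the C9 acyl group.

## Further compounds

F1 | step 15 | (2S,3S,5Z)-2-(TBS-oxy)-1-hydroxy-5-methyl-3-(prop-1-en-2-yl)undec-5-en-9-one | C=C(C)[C@H](C/C(C)=C\CCC(=O)CC)[C@H](O[Si](C)(C)C(C)(C)C)CO
F2 | step 15 | (2S,3S,5Z)-2-(TBS-oxy)-5-methyl-9-oxo-3-(prop-1-en-2-yl)undec-5-enal | C=C(C)[C@H](C/C(C)=C\CCC(=O)CC)[C@H](O[Si](C)(C)C(C)(C)C)C=O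
F3 | step 15 | 5-chloro-8β-(TBS-oxy)-9α-hydroxy-4,5-seco-7-epi-10βH-eremophil-11-en-3-one (C5 configuration immaterial) | C=C(C)[C@@H]1CC(C)(Cl)[C@H](CCC(=O)CC)[C@H](O)[C@H]1O[Si](C)(C)C(C)(C)C
F4 | step 15 | 5-chloro-8β-(TBS-oxy)-3,9α-bis(trimethylsilyloxy)-4,5-seco-7-epi-10βH-eremophila-3E,11-diene | C=C(C)[C@@H]1CC(C)(Cl)[C@H](CC/C(O[Si](C)(C)C)=C\C)[C@H](O[Si](C)(C)C)[C@H]1O[Si](C)(C)C(C)(C)C
F5 | step 15 | 5-chloro-8β-(TBS-oxy)-3,9α-bis(trimethylsilyloxy)-4,5-seco-7-epi-10βH-eremophila-2E,11-diene | C=C(C)[C@@H]1CC(C)(Cl)[C@H](C/C=C(/O[Si](C)(C)C)CC)[C@H](O[Si](C)(C)C)[C@H]1O[Si](C)(C)C(C)(C)C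
F6 | step 12 | (6Z,9S,10S)-11-(benzyloxy)-10-(TBS-oxy)-7-methyl-9-(prop-1-en-2-yl)undec-6-en-3-one | C=C(C)[C@H](C/C(C)=C\CCC(=O)CC)[C@H](O[Si](C)(C)C(C)(C)C)COCc1ccccc1
F7 | step 12 | (3E,6Z,9S,10S)-11-(benzyloxy)-10-(TBS-oxy)-7-methyl-9-(prop-1-en-2-yl)-3-(TIPS-oxy)undeca-3,6-diene | C=C(C)[C@H](C/C(C)=C\C/C=C(/O[Si](C(C)C)(C(C)C)C(C)C)CC)[C@H](O[Si](C)(C)C(C)(C)C)COCc1ccccc1
F0 | step 17 | none | none
F8 | step 18 | 3α,9β-bis{2-[bis(2,2,2-trifluoroethoxy)phosphoryl]propanoyloxy}-8β-(TBS-oxy)-7-epi-10βH-eremophil-11-ene | C=C(C)[C@@H]1C[C@@]2(C)[C@H](CC[C@@H](OC(=O)C(C)P(=O)(OCC(F)(F)F)OCC(F)(F)F)[C@@H]2C)[C@@H](OC(=O)C(C)P(=O)(OCC(F)(F)F)OCC(F)(F)F)[C@H]1O[Si](C)(C)C(C)(C)C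
A1 | alternative 1 | cis-1,1-dimethoxy-4a,5-dimethyl-3,4,4a,7,8,8a-hexahydronaphthalen-2(1H)-one | C1C[C@@]2(C)[C@H](CCC=C2C)C(OC)(OC)C1=O
A2 | alternative 1 | 3,3-dimethoxy-5,6-dimethyl-2-vinylbicyclo[2.2.2]oct-5-en-2-ol (vinyl group syn to the C5=C6 bridge) | C=C[C@]1(O)C(OC)(OC)[C@H]2CC[C@@H]1C(C)=C2C
A3 | alternative 2 | 3α-(tert-butyldimethylsilyloxy)-9β-hydroxy-10βH-eremophil-11-en-8-one | C=C(C)[C@H]1C[C@@]2(C)[C@H](CC[C@@H](O[Si](C)(C)C(C)(C)C)[C@@H]2C)[C@@H](O)C1=O
A4 | alternative 2 | 3α-(tert-butyldimethylsilyloxy)-8,9-seco-10βH-eremophil-11-ene-8,9-dial | C=C(C)[C@H](C=O)C[C@@]1(C)[C@@H](C=O)CC[C@@H](O[Si](C)(C)C(C)(C)C)[C@@H]1C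
A5 | alternative 3 | cis-fused decalin-4-one with C8 tert-butyldimethylsilyl enol ether and C9 4-methoxybenzyl ether | C1C[C@@]2(C)[C@H](CCCC2=O)C(OCc3ccc(OC)cc3)=C1O[Si](C)(C)C(C)(C)C
A6 | alternative 3 | (7Z)-9-(tert-butyldimethylsilyloxy)-8-(4-methoxybenzyloxy)-2-methyldeca-1,7,9-trien-3-one | C=C(O[Si](C)(C)C(C)(C)C)/C(OCc1ccc(OC)cc1)=C/CCCC(=O)C(C)=C
A7 | alternative 3 | (7Z)-9-(tert-butyldimethylsilyloxy)-8-(4-methoxybenzyloxy)-2-methyldeca-1,7,9-trien-3-ol (either carbinol configuration; the centre is destroyed) | C=C(O[Si](C)(C)C(C)(C)C)/C(OCc1ccc(OC)cc1)=C/CCCC(O)C(C)=C
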